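Compound numbers are those of the steps and of the compound list at the end.

## Analysis of the target

The target is a linear tridepside: three benzoyl units, rings A, B and C, joined by two aryl ester bonds, with the only free carboxyl on ring A. Ring A is a 2-methoxy-3,6-dimethylbenzoic acid acylated at O4, with C5 as its only CH. Ring B is hexasubstituted (C1 carbonyl, C2 methoxy, C3, C5 and C6 methyl, C4 acyloxy), and ring C is a 2,4-dihydroxy-3,6-dimethylbenzoyl group. There is no stereocentre and no axis that is expected to be configurationally stable, so the problem is one of regiochemistry and of bond formation under steric pressure. The sensitive groups are the two aryl esters (hydrolysis, transesterification, photo-Fries cleavage), the electron-rich ortho-oxygenated benzoic acids (easy decarboxylation when free), and the free phenols of ring C. The synthesis is hard because every ester carbonyl lies between two ortho substituents and O4 of ring B lies between two methyl groups. The C–B ester would therefore have to be made from a di-ortho-substituted acid and a di-ortho-substituted phenol, and the three rings differ only in which oxygens are free, methylated or acylated. The strategy rests on ring C: C2-OH, C3-Me and C4-OH (a methyl between two oxygens), C6-Me, C5-H and the C1 carboxyl bound to O4 of ring B map onto a ketene carbon, a 1-siloxypropyne and a 3-methyl enoate. Ring C can therefore be grown on an unhindered enoate ester of ring B instead of being acylated onto it.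

## Retrosynthetic reasoning

**30 ⇒ 29 ⇒ 28.** The last bonds cut are the benzyl–oxygen bond of the ring A ester and the O–Si bond at C4 of ring C. Both are removed without base (hydrogenolysis, acidic fluoride), which matters because the depside esters have phenoxide leaving groups. The silyl group is not an added protecting group; it arrives with the alkyne in the ring-forming step and leaves the two ring C oxygens already differentiated.

**28 ⇒ 20 + 23.** Ring C is cut at C1–C2, C2–C3 and C4–C5. This is preferred to cutting the C–B ester because that ester is the most congested bond of the molecule. In 20 the same ester exists as a plain enoate of the ring B phenol, with no ortho substituent on the acyl side. The forward reaction has to turn the diazo enone 20 into the vinylketene 24, combine it with the siloxyalkyne 23 so that the alkyne methyl ends up between the two oxygens, and close the six-membered ring at the enoate carbon.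

**20 ⇒ 18.** The diazo group is traced back to the methyl ketone 18 by diazo transfer. Acylation of a diazoalkane by an acid chloride of a mesaconate-type half ester is not used, because a diazoalkane is a 1,3-dipole and adds readily to a fumarate-type double bond. Activating the methyl ketone as its trifluoroacetyl derivative 19 and transferring the diazo group avoids that.

**18 ⇒ 12 + 16; 16 ⇒ 15 ⇒ 13 + 14.** The enoate ester C–O bond is cut to the ring B phenol 12 and the keto acid 16 (used as its chloride 17). The acyl partner is unhindered, so the hindered phenol should be acylated without difficulty. The acid comes from a Wittig reaction of the diketone 13 with the ylide 14, which makes the trisubstituted C=C bond and sets the E geometry in one step; the tert-butyl ester 15 is opened by acid, so no hydroxide meets the Michael acceptor.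

**12 ⇒ 11 ⇒ 10 ⇒ 8 + 3.** The B–A ester C–O bond is cut to the ring B acid 8 (as chloride 9) and the dihydroxy ester 3. The free 4-hydroxyl of 3 has one ortho methyl only, and the 2-hydroxyl is tied up by a hydrogen bond to the ester carbonyl, so 3 needs no protection. The remaining phenol is methylated afterwards (10 ⇒ 11), and the methoxymethyl ether on O4 of ring B is removed last (11 ⇒ 12).

**8 ⇒ 7 ⇒ 6 ⇒ 5 ⇒ 4 ⇒ 3.** Ring B is ring A plus one methyl at C5, so both come from the same ester 3. C5 is the only free ring position of 3 and is activated by both hydroxyls; it is formylated (4) and the formyl group is reduced to methyl (5). The carboxyl then differentiates the two hydroxyls: the non-chelated 4-hydroxyl is protected (6), the chelated 2-hydroxyl methylated (7), and the benzyl ester hydrogenolysed to the hindered acid 8 without saponification.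

**3 ⇒ 2 ⇒ 1.** The carboxyl of 2 is introduced by carboxylation of the symmetric resorcinol 1, whose two open positions are equivalent, so one acid results. Selective O-benzylation of the carboxylate gives 3.

**23 ⇒ 21.** The siloxyalkyne is cut at the C–O bond: the acetylide 21 is oxidised to the ynolate 22 and silylated on oxygen.

## Alternatives that were turned down

**Alternative 1:** Ring A is disconnected at C1–carboxyl and C6–CH2 by inserting the C1–C6 aryne of ring A into a C–C bond of a malonate. In the forward step the silyl triflate A2 releases the aryne with CsF, the anion of dibenzyl malonate A3 adds at C6 (remote from the methoxy group), and the C1 aryl anion closes onto an ester carbonyl; the four-membered ring then fragments to the diester A1.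
- For it: the methoxy group controls the regiochemistry, two C–C bonds form at once, and the conditions are mild and non-photochemical. On predictability of the key step it is probably stronger than a photochemical benzannulation on a depside.
- Against it: the C6 substituent arrives as CH2CO2Bn, not CH3, so a carboxyl must later be removed selectively next to an electron-rich benzoic acid that itself decarboxylates easily. A2 is itself a pentasubstituted benzene that needs the same phenol differentiation plus an ortho-silylation. Ring A is also the cheapest part of the target: carboxylation of 1 sets the same pattern in one step. Neither hindered ester is addressed.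
- Comparison: the chosen strategy accepts a riskier key step but spends it on the hardest bond of the molecule, and delivers ring C with its two oxygens already differentiated.

**Alternative 2:** The B–A ester is cut on both sides of its carbonyl carbon, which comes from CO. In the forward step the aryl iodide A5, CO and the phenol A6 are combined with Pd(OAc)2, Xantphos and K3PO4 to give A4, which has the same structure as 11.
- For it: the hindered acid 8 need not be prepared or activated, and the union is convergent. At the B–A junction it is at least as direct as steps 7 and 8.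
- Against it: oxidative addition of zerovalent palladium to a di-ortho-substituted, electron-rich iodide is slow, and the acylpalladium must be captured by a weakly nucleophilic, ortho-substituted phenoxide, so reduction of the iodide and direct C–O coupling compete. A5 has no carboxyl to tell its two oxygens apart, whereas in 5 the hydrogen-bonded ester does this. The more congested C–B ester is left to classical esterification.
- Comparison: the chosen strategy solves the C–B junction by ring construction and forms the easier B–A ester conventionally. The two ideas are compatible, since A4 is 11.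

**Alternative 3:** Ring B is cut at C3–C4 and C1–C6 into a three-carbon bis-nucleophile already esterified to ring A and a three-carbon bis-electrophile. In the forward step the bis-silyl dienol ether A8 and the acid chloride A9 react under TiCl4 to give, after cyclisation and aromatisation, the dihydroxy depside A7.
- For it: the hexasubstituted ring B with all three methyl groups forms in one step, and the B–A ester is carried in as an unhindered β-keto ester. For the construction of ring B it is shorter than steps 3 to 7 of the chosen route.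
- Against it: A8 derives from an aryl β-keto ester, which loses aryloxide easily on enolisation or under TiCl4 (acylketene formation). The diene must also discriminate C- from O-acylation by A9. A7 has both ring B hydroxyls free, and the more reactive 4-hydroxyl must stay open for acylation while the chelated 2-hydroxyl is methylated, which costs protection steps. Ring C must then still be esterified onto the di-ortho-methyl phenol with a di-ortho-substituted acid.
- Comparison: both strategies carry a hindered aryl ester through a benzannulation as an unhindered acyclic ester. The chosen one applies this to the ring where the ester is hardest to make, runs under neutral conditions, and needs no later regioselective alkylation.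

Key step: step 16

## Route

Remarks on the chemistry:
- The target has no stereocentre. The only stereochemical element of the route is the E geometry of the enoate in 15 to 26, which disappears on aromatisation. 25 and 27 each carry one transient sp3 carbon and would form as racemates.
- 1, 13, 14 and 21 are taken as commercial.
- The diazoketone is made by diazo transfer to a methyl ketone, not from diazomethane and an acid chloride, because diazomethane would add to the doubly activated C=C bond.

Step 1
Reactants: 1 2,5-dimethylbenzene-1,3-diol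
Product: 2 2,4-dihydroxy-3,6-dimethylbenzoic acid
Conditions: KHCO3, CO2 (1 atm), glycerol, 130 °C; then cold aq. HCl
Reagents that add atoms: carbon dioxide, O=C=O
Why: Kolbe–Schmitt carboxylation of an electron-rich resorcinol; the two open positions of 1 are equivalent by symmetry and C2 is blocked, so only one acid can form, and cold acidification limits decarboxylation.

Step 2
Reactants: 2 2,4-dihydroxy-3,6-dimethylbenzoic acid
Product: 3 benzyl 2,4-dihydroxy-3,6-dimethylbenzoate
Conditions: BnBr (1.05 equiv), KHCO3 (1.1 equiv), DMF, rt
Reagents that add atoms: benzyl bromide, BrCc1ccccc1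
Why: SN2 alkylation of the carboxylate; hydrogen carbonate deprotonates only the carboxylic acid, so both phenols should stay free.

Step 3
Reactants: 3 benzyl 2,4-dihydroxy-3,6-dimethylbenzoate
Product: 4 benzyl 3-formyl-4,6-dihydroxy-2,5-dimethylbenzoate (the C5-formyl derivative of 3)
Conditions: Cl2CHOMe (1.5 equiv), TiCl4 (3 equiv), CH2Cl2, −10 → 0 °C; then aq. HCl
Reagents that add atoms: dichloromethyl methyl ether, COC(Cl)Cl
Why: Rieche formylation; C5 is the only unsubstituted ring carbon, ortho to the 4-hydroxyl and para to the 2-hydroxyl, and the titanium phenoxide directs the electrophile ortho.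

Step 4
Reactants: 4 benzyl 3-formyl-4,6-dihydroxy-2,5-dimethylbenzoate
Product: 5 benzyl 2,4-dihydroxy-3,5,6-trimethylbenzoate
Conditions: Et3SiH (3 equiv), CF3CO2H, CH2Cl2, 0 °C → rt
Reagents that add atoms: none
Why: Ionic hydrogenation of an aryl aldehyde to a methyl group; two hydride transfers pass through a benzylic cation stabilised by the ortho and para hydroxyls, and the benzyl ester is not hydrogenolysed under these conditions.

Step 5
Reactants: 5 benzyl 2,4-dihydroxy-3,5,6-trimethylbenzoate
Product: 6 benzyl 2-hydroxy-4-(methoxymethoxy)-3,5,6-trimethylbenzoate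
Conditions: MOMCl (1.2 equiv), iPr2NEt (1.5 equiv), CH2Cl2, 0 °C → rt
Reagents that add atoms: chloromethyl methyl ether, COCCl
Why: O-alkylation with a small, reactive electrophile; the 2-hydroxyl is hydrogen-bonded to the ester carbonyl and inert under amine base, so the 4-hydroxyl should react despite its two ortho methyls.

Step 6
Reactants: 6 benzyl 2-hydroxy-4-(methoxymethoxy)-3,5,6-trimethylbenzoate
Product: 7 benzyl 2-methoxy-4-(methoxymethoxy)-3,5,6-trimethylbenzoate
Conditions: MeI (3 equiv), K2CO3 (2 equiv), DMF, 40 °C
Reagents that add atoms: iodomethane, CI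
Why: Williamson methylation of the chelated phenol under carbonate in a dipolar solvent; no other acidic site is present.

Step 7
Reactants: 7 benzyl 2-methoxy-4-(methoxymethoxy)-3,5,6-trimethylbenzoate
Product: 8 2-methoxy-4-(methoxymethoxy)-3,5,6-trimethylbenzoic acid
Conditions: H2 (1 atm), 10% Pd/C, EtOAc, rt
Reagents that add atoms: none
Why: Hydrogenolysis of the benzyl ester frees the di-ortho-substituted acid without a slow saponification; the acetal and the aryl ethers are inert.

Step 8
Reactants: 8 2-methoxy-4-(methoxymethoxy)-3,5,6-trimethylbenzoic acid; 3 benzyl 2,4-dihydroxy-3,6-dimethylbenzoate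
Product: 10 benzyl 2-hydroxy-4-{[2-methoxy-4-(methoxymethoxy)-3,5,6-trimethylbenzoyl]oxy}-3,6-dimethylbenzoate, via acid chloride 9 (not isolated)
Conditions: 1-chloro-N,N,2-trimethylprop-1-en-1-amine (1.2 equiv), CH2Cl2, 0 °C → rt; then 3 (1.0 equiv), Et3N (1.5 equiv), DMAP (0.2 equiv), CH2Cl2, 0 °C → rt
Reagents that add atoms: none
Why: The chloroenamine forms the acid chloride without free HCl, so the acetal survives; acyl substitution should occur at the 4-hydroxyl of 3, because the 2-hydroxyl is hydrogen-bonded and flanked by ester and methyl.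

Step 9
Reactants: 10 benzyl 2-hydroxy-4-{[2-methoxy-4-(methoxymethoxy)-3,5,6-trimethylbenzoyl]oxy}-3,6-dimethylbenzoate
Product: 11 benzyl 2-methoxy-4-{[2-methoxy-4-(methoxymethoxy)-3,5,6-trimethylbenzoyl]oxy}-3,6-dimethylbenzoate
Conditions: MeI (3 equiv), K2CO3 (2 equiv), DMF, rt → 40 °C
Reagents that add atoms: iodomethane, CI
Why: Williamson methylation of the only remaining phenol; the diaryl ester carbonyl is shielded by its ortho methoxy and methyl groups, and the meta-disposed phenoxide cannot reach the acyl group on O4, so neither cleavage nor acyl migration is expected.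

Step 10
Reactants: 11 benzyl 2-methoxy-4-{[2-methoxy-4-(methoxymethoxy)-3,5,6-trimethylbenzoyl]oxy}-3,6-dimethylbenzoate
Product: 12 benzyl 4-[(4-hydroxy-2-methoxy-3,5,6-trimethylbenzoyl)oxy]-2-methoxy-3,6-dimethylbenzoate
Conditions: HCl (1.25 M in MeOH), THF, 40 °C
Reagents that add atoms: none
Why: Acid-catalysed acetal exchange removes the methoxymethyl group as its dimethyl acetal, and methanol traps the oxocarbenium ion before it can alkylate C5 of ring A; both hindered esters should resist methanolysis.

Step 11
Reactants: 13 butane-2,3-dione; 14 tert-butyl (triphenylphosphoranylidene)acetate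
Product: 15 tert-butyl (2E)-3-methyl-4-oxopent-2-enoate
Conditions: 13 (2 equiv), CH2Cl2, 0 °C → rt
Reagents that add atoms: none
Why: Wittig olefination of an activated 1,2-diketone by a stabilised ylide; excess diketone suppresses double olefination, and the E isomer (ester trans to acetyl) should predominate, with any Z isomer removed by chromatography.

Step 12
Reactants: 15 tert-butyl (2E)-3-methyl-4-oxopent-2-enoate
Product: 16 (2E)-3-methyl-4-oxopent-2-enoic acid
Conditions: CF3CO2H/CH2Cl2 (1:1), rt
Reagents that add atoms: none
Why: Acidolysis of the tert-butyl ester through the tert-butyl cation; no base meets the Michael acceptor, and the E acid cannot close to a lactol.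

Step 13
Reactants: 16 (2E)-3-methyl-4-oxopent-2-enoic acid; 12 benzyl 4-[(4-hydroxy-2-methoxy-3,5,6-trimethylbenzoyl)oxy]-2-methoxy-3,6-dimethylbenzoate
Product: 18 benzyl 2-methoxy-4-[(2-methoxy-3,5,6-trimethyl-4-{[(2E)-3-methyl-4-oxopent-2-enoyl]oxy}benzoyl)oxy]-3,6-dimethylbenzoate, via acid chloride 17 (not isolated)
Conditions: (COCl)2 (1.2 equiv), DMF (cat.), CH2Cl2, 0 °C → rt, evaporate; then 12, pyridine (3 equiv), DMAP (0.1 equiv), CH2Cl2, 0 °C → rt
Reagents that add atoms: none
Why: Acylation of the di-ortho-methyl phenol by an unhindered acid chloride through its acylpyridinium ion; pyridine instead of a trialkylamine limits γ-deprotonation of the acid chloride to a vinylketene, which would deconjugate the double bond.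

Step 14
Reactants: 18 benzyl 2-methoxy-4-[(2-methoxy-3,5,6-trimethyl-4-{[(2E)-3-methyl-4-oxopent-2-enoyl]oxy}benzoyl)oxy]-3,6-dimethylbenzoate
Product: 20 benzyl 4-[(4-{[(2E)-5-diazo-3-methyl-4-oxopent-2-enoyl]oxy}-2-methoxy-3,5,6-trimethylbenzoyl)oxy]-2-methoxy-3,6-dimethylbenzoate, via trifluoroacetyl diketone 19 (not isolated)
Conditions: LiN(SiMe3)2 (1.1 equiv), THF, −78 °C (18 added to the base); CF3CO2CH2CF3 (1.2 equiv), −78 °C; aq. HCl work-up; then MeSO2N3 (1.5 equiv), Et3N (1.5 equiv), H2O (1 equiv), MeCN, rt
Reagents that add atoms: methanesulfonyl azide, CS(=O)(=O)N=[N+]=[N-]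
Why: Detrifluoroacetylative diazo transfer, the standard entry to α,β-unsaturated diazoketones; the methyl group is the only enolisable position of the ketone, the kinetic enolate is trifluoroacetylated, and the 1,3-diketone accepts the diazo group with loss of the trifluoroacetyl group onto the sulfonamide.

Step 15
Reactants: 21 prop-1-ynyllithium
Product: 23 triisopropyl(prop-1-yn-1-yloxy)silane, via lithium ynolate 22 (not isolated)
Conditions: t-BuOOH (1.0 equiv), LiN(SiMe3)2 (1.0 equiv), THF, −78 °C; 21, −78 → 0 °C; then iPr3SiOSO2CF3 (1.05 equiv), −78 → 0 °C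
Reagents that add atoms: tert-butyl hydroperoxide, CC(C)(C)OO; triisopropylsilyl trifluoromethanesulfonate, CC(C)[Si](OS(=O)(=O)C(F)(F)F)(C(C)C)C(C)C
Why: Oxidation of a lithium acetylide by lithium tert-butyl peroxide gives the ynolate, and the bulky silyl triflate silylates it on oxygen, a general route to 1-siloxyalkynes.

Step 16
Reactants: 20 benzyl 4-[(4-{[(2E)-5-diazo-3-methyl-4-oxopent-2-enoyl]oxy}-2-methoxy-3,5,6-trimethylbenzoyl)oxy]-2-methoxy-3,6-dimethylbenzoate; 23 triisopropyl(prop-1-yn-1-yloxy)silane
Product: 28 benzyl 4-{[4-({2-hydroxy-3,6-dimethyl-4-[(triisopropylsilyl)oxy]benzoyl}oxy)-2-methoxy-3,5,6-trimethylbenzoyl]oxy}-2-methoxy-3,6-dimethylbenzoate, via vinylketene 24 (not isolated), via alkenylcyclobutenone 25 (not isolated), via dienylketene 26 (not isolated), via cyclohexadienone 27 (not isolated)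
Conditions: 23 (2 equiv), ClCH2CH2Cl (degassed), hν (365 nm), rt; then 80 °C in the dark
Reagents that add atoms: none
Why: Excitation of the diazo enone expels nitrogen and Wolff rearrangement gives the vinylketene 24, whose ketene C=C bond adds to 23 in a [2+2] cycloaddition to give the cyclobutenone 25. Heating opens 25 by a reversible four-electron electrocyclic reaction to the dienylketene 26, which closes by thermal disrotatory 6π-electrocyclisation (bond C1–C2, six-membered carbocycle) to the dienone 27 and tautomerises to the phenol 28. The closest known reaction is the photochemical Danheiser benzannulation of α,β-unsaturated α′-diazoketones with siloxyalkynes; what is new here is only the ester on the vinylketene terminus. No stereocentre remains, since the sp3 carbons of 25 and 27 are erased on aromatisation. The step needs the methyl between the two oxygens, and the polarisation of 23 secures this: its nucleophilic methyl-bearing carbon bonds to the ketene carbonyl carbon (C2–C3) and its oxygen-bearing carbon to the ketene α-carbon (C4–C5). The E geometry of the enoate keeps the aryloxycarbonyl group on the outside of the closing triene and away from an oxa-6π closure of the ketene onto the ester carbonyl. Because ring opening of 25 is reversible, only the dienylketene geometry that can cyclise is drained off. Irradiation at 365 nm, where only the diazo enone absorbs, should spare the two aryl esters from photo-Fries cleavage.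

Step 17
Reactants: 28 benzyl 4-{[4-({2-hydroxy-3,6-dimethyl-4-[(triisopropylsilyl)oxy]benzoyl}oxy)-2-methoxy-3,5,6-trimethylbenzoyl]oxy}-2-methoxy-3,6-dimethylbenzoate
Product: 29 benzyl 4-({4-[(2,4-dihydroxy-3,6-dimethylbenzoyl)oxy]-2-methoxy-3,5,6-trimethylbenzoyl}oxy)-2-methoxy-3,6-dimethylbenzoate
Conditions: HF·pyridine, THF/pyridine, 0 °C → rt
Reagents that add atoms: none
Why: Fluoride cleavage of the aryl silyl ether under mildly acidic conditions; no free phenoxide is formed, so the depside esters are not exposed to base.

Step 18
Reactants: 29 benzyl 4-({4-[(2,4-dihydroxy-3,6-dimethylbenzoyl)oxy]-2-methoxy-3,5,6-trimethylbenzoyl}oxy)-2-methoxy-3,6-dimethylbenzoate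
Product: 30 4-({4-[(2,4-dihydroxy-3,6-dimethylbenzoyl)oxy]-2-methoxy-3,5,6-trimethylbenzoyl}oxy)-2-methoxy-3,6-dimethylbenzoic acid
Conditions: H2 (1 atm), 10% Pd/C, EtOAc, rt
Reagents that add atoms: none
Why: Hydrogenolysis of the benzyl ester frees the ring A acid under neutral conditions; aryl esters, phenols and aryl ethers are inert.

## Compound list

1 | 2,5-dimethylbenzene-1,3-diol | Cc1cc(O)c(C)c(O)c1 | starting material
2 | 2,4-dihydroxy-3,6-dimethylbenzoic acid | Cc1cc(O)c(C)c(O)c1C(=O)O | intermediate
3 | benzyl 2,4-dihydroxy-3,6-dimethylbenzoate | Cc1cc(O)c(C)c(O)c1C(=O)OCc1ccccc1 | intermediate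
4 | benzyl 3-formyl-4,6-dihydroxy-2,5-dimethylbenzoate | Cc1c(C=O)c(O)c(C)c(O)c1C(=O)OCc1ccccc1 | intermediate
5 | benzyl 2,4-dihydroxy-3,5,6-trimethylbenzoate | Cc1c(C)c(O)c(C)c(O)c1C(=O)OCc1ccccc1 | intermediate
6 | benzyl 2-hydroxy-4-(methoxymethoxy)-3,5,6-trimethylbenzoate | COCOc1c(C)c(C)c(C(=O)OCc2ccccc2)c(O)c1C | intermediate
7 | benzyl 2-methoxy-4-(methoxymethoxy)-3,5,6-trimethylbenzoate | COCOc1c(C)c(C)c(C(=O)OCc2ccccc2)c(OC)c1C | intermediate
8 | 2-methoxy-4-(methoxymethoxy)-3,5,6-trimethylbenzoic acid | COCOc1c(C)c(C)c(C(=O)O)c(OC)c1C | intermediate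
9 | 2-methoxy-4-(methoxymethoxy)-3,5,6-trimethylbenzoyl chloride | COCOc1c(C)c(C)c(C(Cl)=O)c(OC)c1C | intermediate
10 | benzyl 2-hydroxy-4-{[2-methoxy-4-(methoxymethoxy)-3,5,6-trimethylbenzoyl]oxy}-3,6-dimethylbenzoate | COCOc1c(C)c(C)c(C(=O)Oc2cc(C)c(C(=O)OCc3ccccc3)c(O)c2C)c(OC)c1C | intermediate
11 | benzyl 2-methoxy-4-{[2-methoxy-4-(methoxymethoxy)-3,5,6-trimethylbenzoyl]oxy}-3,6-dimethylbenzoate | COCOc1c(C)c(C)c(C(=O)Oc2cc(C)c(C(=O)OCc3ccccc3)c(OC)c2C)c(OC)c1C | intermediate
12 | benzyl 4-[(4-hydroxy-2-methoxy-3,5,6-trimethylbenzoyl)oxy]-2-methoxy-3,6-dimethylbenzoate | COc1c(C)c(OC(=O)c2c(C)c(C)c(O)c(C)c2OC)cc(C)c1C(=O)OCc1ccccc1 | intermediate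
13 | butane-2,3-dione | CC(=O)C(C)=O | starting material
14 | tert-butyl (triphenylphosphoranylidene)acetate | CC(C)(C)OC(=O)C=P(c1ccccc1)(c1ccccc1)c1ccccc1 | starting material
15 | tert-butyl (2E)-3-methyl-4-oxopent-2-enoate | CC(=O)/C(C)=C/C(=O)OC(C)(C)C | intermediate
16 | (2E)-3-methyl-4-oxopent-2-enoic acid | CC(=O)/C(C)=C/C(=O)O | intermediate
17 | (2E)-3-methyl-4-oxopent-2-enoyl chloride | CC(=O)/C(C)=C/C(Cl)=O | intermediate
18 | benzyl 2-methoxy-4-[(2-methoxy-3,5,6-trimethyl-4-{[(2E)-3-methyl-4-oxopent-2-enoyl]oxy}benzoyl)oxy]-3,6-dimethylbenzoate | COc1c(C)c(OC(=O)c2c(C)c(C)c(OC(=O)/C=C(\C)C(C)=O)c(C)c2OC)cc(C)c1C(=O)OCc1ccccc1 | intermediate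
19 | (2E)-7,7,7-trifluoro-3-methyl-4,6-dioxohept-2-enoate ester of the ring B hydroxyl of 12 | COc1c(C)c(OC(=O)c2c(C)c(C)c(OC(=O)/C=C(\C)C(=O)CC(=O)C(F)(F)F)c(C)c2OC)cc(C)c1C(=O)OCc1ccccc1 | intermediate
20 | benzyl 4-[(4-{[(2E)-5-diazo-3-methyl-4-oxopent-2-enoyl]oxy}-2-methoxy-3,5,6-trimethylbenzoyl)oxy]-2-methoxy-3,6-dimethylbenzoate | COc1c(C)c(OC(=O)c2c(C)c(C)c(OC(=O)/C=C(\C)C(=O)C=[N+]=[N-])c(C)c2OC)cc(C)c1C(=O)OCc1ccccc1 | intermediate
21 | prop-1-ynyllithium | [Li]C#CC | starting material
22 | lithium prop-1-yn-1-olate | CC#C[O-].[Li+] | intermediate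
23 | triisopropyl(prop-1-yn-1-yloxy)silane | CC#CO[Si](C(C)C)(C(C)C)C(C)C | intermediate
24 | (2E)-3-methyl-5-oxopenta-2,4-dienoate ester of the ring B hydroxyl of 12 (vinylketene) | COc1c(C)c(OC(=O)c2c(C)c(C)c(OC(=O)/C=C(\C)C=C=O)c(C)c2OC)cc(C)c1C(=O)OCc1ccccc1 | intermediate
25 | (2E)-3-{3-methyl-4-oxo-2-[(triisopropylsilyl)oxy]cyclobut-2-en-1-yl}but-2-enoate ester of the ring B hydroxyl of 12, racemic | COc1c(C)c(OC(=O)c2c(C)c(C)c(OC(=O)/C=C(\C)C3C(=O)C(C)=C3O[Si](C(C)C)(C(C)C)C(C)C)c(C)c2OC)cc(C)c1C(=O)OCc1ccccc1 | intermediate
26 | (2E,4E)-3,6-dimethyl-7-oxo-5-[(triisopropylsilyl)oxy]hepta-2,4,6-trienoate ester of the ring B hydroxyl of 12 (dienylketene, ketenyl carbon and enoate carbon cis across the central double bond) | COc1c(C)c(OC(=O)c2c(C)c(C)c(OC(=O)/C=C(\C)/C=C(\C(C)=C=O)O[Si](C(C)C)(C(C)C)C(C)C)c(C)c2OC)cc(C)c1C(=O)OCc1ccccc1 | intermediate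
27 | 3,6-dimethyl-2-oxo-4-[(triisopropylsilyl)oxy]cyclohexa-3,5-diene-1-carboxylate ester of the ring B hydroxyl of 12, racemic | COc1c(C)c(OC(=O)c2c(C)c(C)c(OC(=O)C3C(C)=CC(O[Si](C(C)C)(C(C)C)C(C)C)=C(C)C3=O)c(C)c2OC)cc(C)c1C(=O)OCc1ccccc1 | intermediate
28 | benzyl 4-{[4-({2-hydroxy-3,6-dimethyl-4-[(triisopropylsilyl)oxy]benzoyl}oxy)-2-methoxy-3,5,6-trimethylbenzoyl]oxy}-2-methoxy-3,6-dimethylbenzoate | COc1c(C)c(OC(=O)c2c(C)c(C)c(OC(=O)c3c(C)cc(O[Si](C(C)C)(C(C)C)C(C)C)c(C)c3O)c(C)c2OC)cc(C)c1C(=O)OCc1ccccc1 | intermediate
29 | benzyl 4-({4-[(2,4-dihydroxy-3,6-dimethylbenzoyl)oxy]-2-methoxy-3,5,6-trimethylbenzoyl}oxy)-2-methoxy-3,6-dimethylbenzoate | COc1c(C)c(OC(=O)c2c(C)c(C)c(OC(=O)c3c(C)cc(O)c(C)c3O)c(C)c2OC)cc(C)c1C(=O)OCc1ccccc1 | intermediate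
30 | 4-({4-[(2,4-dihydroxy-3,6-dimethylbenzoyl)oxy]-2-methoxy-3,5,6-trimethylbenzoyl}oxy)-2-methoxy-3,6-dimethylbenzoic acid | COc1c(C)c(OC(=O)c2c(C)c(C)c(OC(=O)c3c(C)cc(O)c(C)c3O)c(C)c2OC)cc(C)c1C(=O)O | target

## Step count and least certain steps

Total step count: 18. Longest linear sequence: 15 steps (1 to 30 through steps 1 to 10, 13, 14, 16, 17 and 18).

**Step 16 (key step).**
- What may go wrong: photochemical E to Z isomerisation of the diazo enone before loss of nitrogen would put the ester on the inside, where the ketene can close onto the ester carbonyl instead of onto carbon. If the light is absorbed by the aryl esters, photo-Fries cleavage of the depside bonds would follow. The product phenol may also be acylated by the vinylketene, or the nucleophilic alkyne may add in a conjugate sense to the acceptor-substituted enone.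
- Fallback: from 12 and 3, returning at 30, by classical depside chemistry. 3 is dibenzylated (BnBr, K2CO3, DMF) to benzyl 2,4-bis(benzyloxy)-3,6-dimethylbenzoate F1. Its ester is saponified (KOH, aqueous DMSO, 80 °C) to 2,4-bis(benzyloxy)-3,6-dimethylbenzoic acid F2. F2 is joined to the phenol 12 with trifluoroacetic anhydride in toluene (mixed anhydride activation) to give the tribenzyl tridepside F3, and hydrogenolysis of the three benzyl groups over Pd/C gives 30.

**Step 14.**
- What may go wrong: conjugate addition of the ketone enolate to the doubly activated double bond of a second molecule, and attack of the amide base on the unhindered enoate aryl ester with loss of the side chain.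
- Fallback: from 18, returning at 20, without a strong base. Soft enolisation (Me3SiOSO2CF3, Et3N, CH2Cl2, 0 °C) gives the silyl enol ether F4. N-Bromosuccinimide at −78 °C converts it into the bromomethyl ketone F5. N,N′-Ditosylhydrazine and DBU in THF at 0 °C alkylate to the N-alkyl ditosylhydrazine F6, which loses two sulfinate groups to give 20.

**Step 13.**
- What may go wrong: base-induced loss of a γ-proton from the acid chloride gives a vinylketene and hence a deconjugated ester. Addition–elimination of chloride can isomerise the double bond and lead to ring closure of the Z acid chloride. Acylation of the di-ortho-methyl phenol may be slow.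
- Fallback: from 12, returning at 18, forming the double bond on the phenol instead of acylating with it. 12 adds to (triphenylphosphoranylidene)ketene in toluene to give the aryl (triphenylphosphoranylidene)acetate F7, and Wittig reaction of F7 with 13 gives 18.

**Step 8.**
- What may go wrong: slow acyl transfer from the di-ortho-substituted acid chloride, loss of the acetal if HCl accumulates, and incomplete discrimination between the two hydroxyls of 3.
- Fallback: from 3, returning at 11 (step 9 is then not needed), using a single, fully deprotonated phenol. 3 is protected (MOMCl, iPr2NEt) as benzyl 2-hydroxy-4-(methoxymethoxy)-3,6-dimethylbenzoate F8, methylated (MeI, K2CO3, DMF) to benzyl 2-methoxy-4-(methoxymethoxy)-3,6-dimethylbenzoate F9, and deprotected (HCl, MeOH) to benzyl 4-hydroxy-2-methoxy-3,6-dimethylbenzoate F10. The sodium phenoxide of F10 (NaH, THF) is then acylated by 9 to give 11.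

## Further compounds

F1 | step 16 | benzyl 2,4-bis(benzyloxy)-3,6-dimethylbenzoate | Cc1cc(OCc2ccccc2)c(C)c(OCc2ccccc2)c1C(=O)OCc1ccccc1
F2 | step 16 | 2,4-bis(benzyloxy)-3,6-dimethylbenzoic acid | Cc1cc(OCc2ccccc2)c(C)c(OCc2ccccc2)c1C(=O)O
F3 | step 16 | benzyl 4-[(4-{[2,4-bis(benzyloxy)-3,6-dimethylbenzoyl]oxy}-2-methoxy-3,5,6-trimethylbenzoyl)oxy]-2-methoxy-3,6-dimethylbenzoate | COc1c(C)c(OC(=O)c2c(C)c(C)c(OC(=O)c3c(C)cc(OCc4ccccc4)c(C)c3OCc3ccccc3)c(C)c2OC)cc(C)c1C(=O)OCc1ccccc1
F4 | step 14 | (2E)-3-methyl-4-[(trimethylsilyl)oxy]penta-2,4-dienoate ester of the ring B hydroxyl of 12 | COc1c(C)c(OC(=O)c2c(C)c(C)c(OC(=O)/C=C(\C)C(=C)O[Si](C)(C)C)c(C)c2OC)cc(C)c1C(=O)OCc1ccccc1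
F5 | step 14 | (2E)-5-bromo-3-methyl-4-oxopent-2-enoate ester of the ring B hydroxyl of 12 | COc1c(C)c(OC(=O)c2c(C)c(C)c(OC(=O)/C=C(\C)C(=O)CBr)c(C)c2OC)cc(C)c1C(=O)OCc1ccccc1
F6 | step 14 | (2E)-5-[1,2-bis(4-methylbenzenesulfonyl)hydrazinyl]-3-methyl-4-oxopent-2-enoate ester of the ring B hydroxyl of 12 | COc1c(C)c(OC(=O)c2c(C)c(C)c(OC(=O)/C=C(\C)C(=O)CN(NS(=O)(=O)c3ccc(C)cc3)S(=O)(=O)c3ccc(C)cc3)c(C)c2OC)cc(C)c1C(=O)OCc1ccccc1
F7 | step 13 | (triphenylphosphoranylidene)acetate ester of the ring B hydroxyl of 12 | COc1c(C)c(OC(=O)c2c(C)c(C)c(OC(=O)C=P(c3ccccc3)(c3ccccc3)c3ccccc3)c(C)c2OC)cc(C)c1C(=O)OCc1ccccc1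
F8 | step 8 | benzyl 2-hydroxy-4-(methoxymethoxy)-3,6-dimethylbenzoate | COCOc1cc(C)c(C(=O)OCc2ccccc2)c(O)c1C
F9 | step 8 | benzyl 2-methoxy-4-(methoxymethoxy)-3,6-dimethylbenzoate | COCOc1cc(C)c(C(=O)OCc2ccccc2)c(OC)c1C
F10 | step 8 | benzyl 4-hydroxy-2-methoxy-3,6-dimethylbenzoate | COc1c(C)c(O)cc(C)c1C(=O)OCc1ccccc1
A1 | alternative 1 | benzyl 6-[2-(benzyloxy)-2-oxoethyl]-2-methoxy-4-(methoxymethoxy)-3-methylbenzoate | COCOc1cc(CC(=O)OCc2ccccc2)c(C(=O)OCc2ccccc2)c(OC)c1C
A2 | alternative 1 | 2-methoxy-4-(methoxymethoxy)-3-methyl-6-(trimethylsilyl)phenyl trifluoromethanesulfonate | COCOc1cc([Si](C)(C)C)c(OS(=O)(=O)C(F)(F)F)c(OC)c1C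
A3 | alternative 1 | dibenzyl malonate | O=C(CC(=O)OCc1ccccc1)OCc1ccccc1
A4 | alternative 2 | benzyl 2-methoxy-4-{[2-methoxy-4-(methoxymethoxy)-3,5,6-trimethylbenzoyl]oxy}-3,6-dimethylbenzoate | COCOc1c(C)c(C)c(C(=O)Oc2cc(C)c(C(=O)OCc3ccccc3)c(OC)c2C)c(OC)c1C
A5 | alternative 2 | 1-iodo-2-methoxy-4-(methoxymethoxy)-3,5,6-trimethylbenzene | COCOc1c(C)c(C)c(I)c(OC)c1C
A6 | alternative 2 | benzyl 4-hydroxy-2-methoxy-3,6-dimethylbenzoate | COc1c(C)c(O)cc(C)c1C(=O)OCc1ccccc1
A7 | alternative 3 | benzyl 4-[(2,4-dihydroxy-3,5,6-trimethylbenzoyl)oxy]-2-methoxy-3,6-dimethylbenzoate | COc1c(C)c(OC(=O)c2c(C)c(C)c(O)c(C)c2O)cc(C)c1C(=O)OCc1ccccc1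
A8 | alternative 3 | benzyl 4-{[1,3-bis(trimethylsilyloxy)penta-1,3-dien-1-yl]oxy}-2-methoxy-3,6-dimethylbenzoate (double-bond geometry not defined) | COc1c(C)c(OC(O[Si](C)(C)C)=CC(O[Si](C)(C)C)=CC)cc(C)c1C(=O)OCc1ccccc1
A9 | alternative 3 | (2E)-3-methoxy-2-methylbut-2-enoyl chloride | CO/C(C)=C(\C)C(Cl)=O
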